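**Retrosynthetic overview**
1. Feature: the quaternary C6 of the 5,6,7,8-tetrahydroquinoline and its chain C6–CH2–CH2–N can be folded onto the picolylic ring carbon C5. A temporary N–C5 bond gives a pyrrolidine (N, C5, C6, CH2, CH) cis-fused to the carbocycle C4a–C5–C6–C7–C8–C8a.
2. Target 20 ⇐ formamide 19 ⇐ amine 18 ⇐ amino acid 17 (N-methylation, N-formylation, decarboxylation). 17 ⇐ cycloadduct 14 by lactone opening and hydrogenolysis of the template N–CH(Ph) bond and the picolylic N–C5 bond.
3. 14 ⇐ aldehyde 8 + (5R)-5-phenylmorpholin-2-one 12 by an intramolecular azomethine ylide [3+2] cycloaddition that forms C5–N, C5–C6 and CH2–CH.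
4. 8 ⇐ 2-methylnicotinaldehyde 1 (acetal, picolylic lithiation, 2,3-dibromopropene 3), then Suzuki coupling with boronic acid 7. 12 ⇐ (R)-phenylglycinol 9 + phenyl bromoacetate 10.
5. Ring order: pyridine bought; morpholinone template (step 5); carbocycle and pyrrolidine together (step 6); pyrrolidine and template opened again (step 7).

Key step: step 6

Remarks on the chemistry:
- Locants C5–C8a refer to the tetrahydroquinoline of the target. Tricyclic intermediates are numbered as 1H-pyrrolo[2,3-f]quinolines (N1; C2 = former lactone α-carbon; C3a = quinoline C6; C9b = quinoline C5).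
- The target is (S) at C6.
- Assumption: the ylide reacts in its E geometry (pyridyl syn to the lactone α-C–H, away from the template CHPh carbon) on the face opposite the pseudoaxial phenyl. On this model the (5R)-template gives the (S)-configured C6. If the opposite sense were found, the same steps would be run with the (5S)-template from (S)-phenylglycinol.

**Route**

Step 1
Reactants: 1 2-methylpyridine-3-carbaldehyde
Product: 2 3-(1,3-dioxolan-2-yl)-2-methylpyridine
Conditions: HOCH2CH2OH, p-TsOH·H2O (1.1 equiv), PhMe, reflux, Dean–Stark; aq. Na2CO3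
Reagents that add atoms: ethylene glycol, OCCO
Why: Acid-catalysed acetalisation with azeotropic removal of water masks the aldehyde against the amide base of step 2, a full equivalent of acid being used because the pyridine nitrogen buffers it.

Step 2
Reactants: 2 3-(1,3-dioxolan-2-yl)-2-methylpyridine; 3 2,3-dibromoprop-1-ene
Product: 5 2-(3-bromobut-3-en-1-yl)-3-(1,3-dioxolan-2-yl)pyridine, via pyridylmethyllithium 4 (not isolated)
Conditions: LDA (1.1 equiv), THF, −78 °C; then 3 (1.3 equiv), −78 → −30 °C
Reagents that add atoms: none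
Why: Lateral (picolylic) lithiation of the 2-methyl group gives a stabilised anion that is alkylated by SN2 (or the equivalent SN2′) displacement of the allylic bromide, the vinylic bromide being inert at low temperature.

Step 3
Reactants: 5 2-(3-bromobut-3-en-1-yl)-3-(1,3-dioxolan-2-yl)pyridine
Product: 6 2-(3-bromobut-3-en-1-yl)pyridine-3-carbaldehyde
Conditions: 2 M aq. HCl, THF, 50 °C; then NaHCO3
Reagents that add atoms: water, O
Why: Acid-catalysed acetal hydrolysis is placed before the aryl group is introduced, because the vinyl bromide tolerates warm aqueous acid whereas an electron-rich 1-arylvinyl group could hydrate or isomerise.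

Step 4
Reactants: 6 2-(3-bromobut-3-en-1-yl)pyridine-3-carbaldehyde; 7 (3,4-dimethoxyphenyl)boronic acid
Product: 8 2-[3-(3,4-dimethoxyphenyl)but-3-en-1-yl]pyridine-3-carbaldehyde
Conditions: Pd(dppf)Cl2 (3 mol %), K2CO3, dioxane/H2O, 80 °C
Reagents that add atoms: none
Why: Suzuki–Miyaura coupling of the 2-bromo-1-alkene with the arylboronic acid installs the 1,1-disubstituted styrene, and the non-enolisable aldehyde and the pyridine tolerate aqueous carbonate.

Step 5
Reactants: 9 (R)-2-phenylglycinol; 10 phenyl bromoacetate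
Product: 12 (5R)-5-phenylmorpholin-2-one, via phenyl N-[(1R)-2-hydroxy-1-phenylethyl]glycinate 11 (not isolated)
Conditions: i-Pr2NEt, MeCN, rt; used at once in step 6
Reagents that add atoms: none
Why: N-alkylation of the amino alcohol by the α-bromo ester is followed by lactonisation (intramolecular transesterification) driven by loss of phenol, and the stereocentre of phenylglycinol is not touched.

Step 6
Reactants: 8 2-[3-(3,4-dimethoxyphenyl)but-3-en-1-yl]pyridine-3-carbaldehyde; 12 (5R)-5-phenylmorpholin-2-one
Product: 14 morpholinone-fused cis-hexahydropyrrolo[2,3-f]quinoline cycloadduct [3a-(3,4-dimethoxyphenyl); (2R,3aS,9bR); N1–CH(Ph)(R)–CH2–O–C(=O)–C2], via azomethine ylide 13 (not isolated)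
Conditions: PhMe (0.01 M), reflux, Dean–Stark with 4 Å MS; 8 added slowly to 12 (1.3 equiv)
Reagents that add atoms: none
Why: Condensation of aldehyde 8 with the secondary amine 12 gives an iminium ion that loses the lactone α-proton to form the ester-stabilised azomethine ylide 13, which adds suprafacially across the tethered 1-arylvinyl group. The closest known reaction type is the intramolecular [3+2] cycloaddition of amino-ester-derived stabilised azomethine ylides of ortho-alkenyl aryl aldehydes, including ylides of 5-phenylmorpholin-2-one, onto unactivated alkenes. The pyrrolidine closes through the two new C–C bonds (C2–C3 and C9b–C3a), and the six-membered carbocycle closes in the same event through the C9b–C3a bond in the fused mode, since the bridged mode would need a seven-membered ring. C3a (S, the later C6) and C9b (R) are set together by the tether, which allows only cis fusion from the E ylide, and by approach of the alkene to the ylide face opposite the pseudoaxial phenyl of the (5R)-template, while C2 (R) follows from the fixed geometry of the lactone half of the ylide. The step needs facial selectivity, secured by the template phenyl, regioselectivity, secured by the tether length, and intramolecular trapping in preference to capture of the ylide by a second aldehyde, secured by high dilution and slow addition of 8.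

Step 7
Reactants: 14 morpholinone-fused cycloadduct
Product: 17 (2R)-2-amino-3-[(6S)-6-(3,4-dimethoxyphenyl)-5,6,7,8-tetrahydroquinolin-6-yl]propanoic acid, via hydroxy acid 15 (not isolated), via pyrrolidine amino acid 16 (not isolated)
Conditions: LiOH, THF/H2O, rt; then AcOH, 20% Pd(OH)2/C, H2 (4 bar), 45 °C; Dowex 50 (aq. NH3)
Reagents that add atoms: lithium hydroxide, [Li+].[OH-]
Why: Saponification opens the lactone irreversibly, after which hydrogenolysis over Pearlman's catalyst in acid should cleave both benzylic-type C–N bonds, first N–CH(Ph) of the template and then the picolylic N1–C9b bond of the 2-(3-pyridyl)pyrrolidine, so that quinoline C5 becomes CH2 while the all-carbon quaternary C6 can neither react nor epimerise.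

Step 8
Reactants: 17 (2R)-2-amino-3-[(6S)-6-(3,4-dimethoxyphenyl)-5,6,7,8-tetrahydroquinolin-6-yl]propanoic acid
Product: 18 2-[(6S)-6-(3,4-dimethoxyphenyl)-5,6,7,8-tetrahydroquinolin-6-yl]ethan-1-amine
Conditions: 2-cyclohexen-1-one (10 mol %), cyclohexanol, 160 °C; then 2 M HCl, then NaOH
Reagents that add atoms: none
Why: Enone-catalysed thermal decarboxylation of an α-amino acid (imine formation, loss of CO2 through an azomethine ylide, protonation and transimination) removes the carboxyl carbon and with it the C2 stereocentre, leaving C6 untouched.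

Step 9
Reactants: 18 2-[(6S)-6-(3,4-dimethoxyphenyl)-5,6,7,8-tetrahydroquinolin-6-yl]ethan-1-amine
Product: 19 N-{2-[(6S)-6-(3,4-dimethoxyphenyl)-5,6,7,8-tetrahydroquinolin-6-yl]ethyl}formamide
Conditions: HCO2Et, reflux
Reagents that add atoms: ethyl formate, CCOC=O
Why: N-Formylation by aminolysis of ethyl formate is clean for an unhindered primary amine and does not affect the pyridine or the aryl ethers.

Step 10
Reactants: 19 N-{2-[(6S)-6-(3,4-dimethoxyphenyl)-5,6,7,8-tetrahydroquinolin-6-yl]ethyl}formamide
Product: 20 N-{2-[(6S)-6-(3,4-dimethoxyphenyl)-5,6,7,8-tetrahydroquinolin-6-yl]ethyl}-N-methylformamide (CNP0346821.1)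
Conditions: NaH (1.1 equiv), THF, 0 °C; MeI (1.05 equiv), 0 °C → rt
Reagents that add atoms: iodomethane, CI
Why: N-Alkylation of the sodium amidate of a secondary formamide by SN2 on iodomethane should be selective, because the amidate is far more nucleophilic than the pyridine nitrogen and only one equivalent of the alkylating agent is offered.

**Compound list**
1 | 2-methylpyridine-3-carbaldehyde | Cc1ncccc1C=O | starting material
2 | 3-(1,3-dioxolan-2-yl)-2-methylpyridine | Cc1ncccc1C1OCCO1 | intermediate
3 | 2,3-dibromoprop-1-ene | C=C(Br)CBr | starting material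
4 | [3-(1,3-dioxolan-2-yl)pyridin-2-yl]methyllithium | [Li]Cc1ncccc1C1OCCO1 | intermediate
5 | 2-(3-bromobut-3-en-1-yl)-3-(1,3-dioxolan-2-yl)pyridine | C=C(Br)CCc1ncccc1C1OCCO1 | intermediate
6 | 2-(3-bromobut-3-en-1-yl)pyridine-3-carbaldehyde | C=C(Br)CCc1ncccc1C=O | intermediate
7 | (3,4-dimethoxyphenyl)boronic acid | COc1ccc(B(O)O)cc1OC | starting material
8 | 2-[3-(3,4-dimethoxyphenyl)but-3-en-1-yl]pyridine-3-carbaldehyde | O=Cc1cccnc1CCC(=C)c1ccc(OC)c(OC)c1 | intermediate
9 | (R)-2-phenylglycinol [(2R)-2-amino-2-phenylethan-1-ol] | N[C@@H](CO)c1ccccc1 | starting material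
10 | phenyl bromoacetate | BrCC(=O)Oc1ccccc1 | starting material
11 | phenyl N-[(1R)-2-hydroxy-1-phenylethyl]glycinate | OC[C@H](NCC(=O)Oc1ccccc1)c1ccccc1 | intermediate
12 | (5R)-5-phenylmorpholin-2-one | O=C1OC[C@@H](c2ccccc2)NC1 | intermediate
13 | E azomethine ylide from 8 and 12 (iminium carbon bearing the pyridyl group, carbanion at the lactone α-carbon) | O=C1OC[C@@H](c2ccccc2)/[N+](=C/c2cccnc2CCC(=C)c2ccc(OC)c(OC)c2)[CH-]1 | intermediate
14 | cis-fused cycloadduct: (2R,3aS,9bR)-3a-(3,4-dimethoxyphenyl)-2,3,3a,4,5,9b-hexahydro-1H-pyrrolo[2,3-f]quinoline with N1 and C2 bridged by the template unit –CH(Ph)–CH2–O–C(=O)– (CHPh carbon R) | COc1ccc([C@@]2(C[C@@H]3C(=O)OC[C@@H](c4ccccc4)N35)CCc3ncccc3[C@@H]25)cc1OC | intermediate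
15 | (2R,3aS,9bR)-3a-(3,4-dimethoxyphenyl)-1-[(1R)-2-hydroxy-1-phenylethyl]-2,3,3a,4,5,9b-hexahydro-1H-pyrrolo[2,3-f]quinoline-2-carboxylic acid | COc1ccc([C@@]2(C[C@H](C(=O)O)N5[C@@H](CO)c4ccccc4)CCc3ncccc3[C@@H]25)cc1OC | intermediate
16 | (2R,3aS,9bR)-3a-(3,4-dimethoxyphenyl)-2,3,3a,4,5,9b-hexahydro-1H-pyrrolo[2,3-f]quinoline-2-carboxylic acid | COc1ccc([C@@]2(C[C@H](C(=O)O)N5)CCc3ncccc3[C@@H]25)cc1OC | intermediate
17 | (2R)-2-amino-3-[(6S)-6-(3,4-dimethoxyphenyl)-5,6,7,8-tetrahydroquinolin-6-yl]propanoic acid | COc1ccc([C@@]2(C[C@@H](N)C(=O)O)CCc3ncccc3C2)cc1OC | intermediate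
18 | 2-[(6S)-6-(3,4-dimethoxyphenyl)-5,6,7,8-tetrahydroquinolin-6-yl]ethan-1-amine | COc1ccc([C@@]2(CCN)CCc3ncccc3C2)cc1OC | intermediate
19 | N-{2-[(6S)-6-(3,4-dimethoxyphenyl)-5,6,7,8-tetrahydroquinolin-6-yl]ethyl}formamide | COc1ccc([C@@]2(CCNC=O)CCc3ncccc3C2)cc1OC | intermediate
20 | N-{2-[(6S)-6-(3,4-dimethoxyphenyl)-5,6,7,8-tetrahydroquinolin-6-yl]ethyl}-N-methylformamide | COc1ccc([C@@]2(CCN(C)C=O)CCc3ncccc3C2)cc1OC | target

**Step count**
Total: 10 steps. Longest linear sequence: 9 steps (1 → 2 → 5 → 6 → 8 → 14 → 17 → 18 → 19 → 20); step 5 is a one-step branch.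

**Steps most likely to fail**

Step 6. The ylide may be captured by a second aldehyde molecule faster than it adds to the unactivated, sterically loaded 1-arylvinyl group. The alkene may also reach both ylide faces, because its aryl group has to pass the template in the transition state. The fallback sets out from 8 and returns at 17. Aldehyde 8 would be heated in toluene or xylene with ethyl N-[(1R)-1-phenylethyl]glycinate (CCOC(=O)CN[C@H](C)c1ccccc1, bought), an acyclic secondary amino ester of the type for which this stabilised-ylide cycloaddition of ortho-alkenyl aryl aldehydes is best established. The cycloadducts are diastereomers, so the isomer with the required ring-fusion configuration, ethyl (2R,3aS,9bR)-3a-(3,4-dimethoxyphenyl)-1-[(1R)-1-phenylethyl]-2,3,3a,4,5,9b-hexahydro-1H-pyrrolo[2,3-f]quinoline-2-carboxylate F1, would be separated by chromatography or crystallisation. The C2 configuration is immaterial, since that centre is lost in step 8. Hydrogenolysis (H2, Pd(OH)2/C, AcOH/EtOH) would remove the phenylethyl group and cut the picolylic bond to give ethyl (2R)-2-amino-3-[(6S)-6-(3,4-dimethoxyphenyl)-5,6,7,8-tetrahydroquinolin-6-yl]propanoate F2. Saponification (LiOH, then neutralisation) would give amino acid 17.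

Step 7. Hydrogen uptake may stop once the template is removed, because the remaining picolylic C–N bond then belongs to a protonated secondary amino acid next to a quaternary carbon. Forcing the reaction may begin to saturate the pyridine ring. The fallback sets out from 16, isolated by ion exchange at the stage where the reaction stops, and returns at 20. Decarboxylation of 16 (2-cyclohexen-1-one cat., cyclohexanol, 160 °C) would give (3aS,9bR)-3a-(3,4-dimethoxyphenyl)-2,3,3a,4,5,9b-hexahydro-1H-pyrrolo[2,3-f]quinoline F3. Reductive methylation (aq. HCHO, NaBH(OAc)3) would give (3aS,9bR)-3a-(3,4-dimethoxyphenyl)-1-methyl-2,3,3a,4,5,9b-hexahydro-1H-pyrrolo[2,3-f]quinoline F4. This neutral tertiary amine is no longer a zwitterion, and its picolylic bond would be cut on its own by hydrogenolysis (H2, Pd/C, AcOH with a little HClO4, rt) to give 2-[(6S)-6-(3,4-dimethoxyphenyl)-5,6,7,8-tetrahydroquinolin-6-yl]-N-methylethan-1-amine F5. Formylation with refluxing ethyl formate would then give 20 directly, so the methylation of step 10 is not needed.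

Step 8. The zwitterion may stay undissolved so that conversion stalls, or the imine intermediates may condense further with the enone at 160 °C. The fallback sets out from 17 and returns at 19. N-Formylation (HCO2H, Ac2O, 0 °C → rt) would give (2R)-3-[(6S)-6-(3,4-dimethoxyphenyl)-5,6,7,8-tetrahydroquinolin-6-yl]-2-formamidopropanoic acid F6. Coupling with N-hydroxyphthalimide (DIC, cat. DMAP, CH2Cl2) would give 1,3-dioxoisoindolin-2-yl (2R)-3-[(6S)-6-(3,4-dimethoxyphenyl)-5,6,7,8-tetrahydroquinolin-6-yl]-2-formamidopropanoate F7. Radical reductive decarboxylation of this redox-active ester ([Ru(bpy)3]Cl2 cat., Hantzsch ester, i-Pr2NEt, blue LED) would give formamide 19 at room temperature.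

**Further compounds**
F1 | step 6 | ethyl (2R,3aS,9bR)-3a-(3,4-dimethoxyphenyl)-1-[(1R)-1-phenylethyl]-2,3,3a,4,5,9b-hexahydro-1H-pyrrolo[2,3-f]quinoline-2-carboxylate | COc1ccc([C@@]2(C[C@H](C(=O)OCC)N5[C@H](C)c4ccccc4)CCc3ncccc3[C@@H]25)cc1OC
F2 | step 6 | ethyl (2R)-2-amino-3-[(6S)-6-(3,4-dimethoxyphenyl)-5,6,7,8-tetrahydroquinolin-6-yl]propanoate | COc1ccc([C@@]2(C[C@@H](N)C(=O)OCC)CCc3ncccc3C2)cc1OC
F3 | step 7 | (3aS,9bR)-3a-(3,4-dimethoxyphenyl)-2,3,3a,4,5,9b-hexahydro-1H-pyrrolo[2,3-f]quinoline | COc1ccc([C@@]2(CCN5)CCc3ncccc3[C@@H]25)cc1OC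
F4 | step 7 | (3aS,9bR)-3a-(3,4-dimethoxyphenyl)-1-methyl-2,3,3a,4,5,9b-hexahydro-1H-pyrrolo[2,3-f]quinoline | COc1ccc([C@@]2(CCN5C)CCc3ncccc3[C@@H]25)cc1OC
F5 | step 7 | 2-[(6S)-6-(3,4-dimethoxyphenyl)-5,6,7,8-tetrahydroquinolin-6-yl]-N-methylethan-1-amine | COc1ccc([C@@]2(CCNC)CCc3ncccc3C2)cc1OC
F6 | step 8 | (2R)-3-[(6S)-6-(3,4-dimethoxyphenyl)-5,6,7,8-tetrahydroquinolin-6-yl]-2-formamidopropanoic acid | COc1ccc([C@@]2(C[C@@H](NC=O)C(=O)O)CCc3ncccc3C2)cc1OC
F7 | step 8 | 1,3-dioxoisoindolin-2-yl (2R)-3-[(6S)-6-(3,4-dimethoxyphenyl)-5,6,7,8-tetrahydroquinolin-6-yl]-2-formamidopropanoate | COc1ccc([C@@]2(C[C@@H](NC=O)C(=O)ON4C(=O)c5ccccc5C4=O)CCc3ncccc3C2)cc1OC
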